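The quinone ring (C1=O between C2–OAr and C6–iPr; C4=O between C3–Me and C5–H) is disconnected at C4–C5 and traced back to a four-membered ring: a 4-hydroxy-4-(1-isopropylvinyl)cyclobutenone that already carries the complete bis(aryl ether) as its 3-aryloxy group. Its ring carbons become C4, C3, C2 and C1; the vinyl group supplies C6 and C5. Heating opens the cyclobutenone to a dienylketene that closes to the six-membered ring with the para-dioxygen pattern and all four substituents in place; silver oxide in the same flask then gives the target quinone. The phenol partner comes from an Ullmann coupling of two thymol-derived rings.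

Key step: step 11

Remark: the target has no stereocentre; the single stereocentre met on the way (the carbinol carbon of 17) is formed racemic and is destroyed in step 11.

Step 1
Reactants: 1 4-bromothymol (4-bromo-5-methyl-2-(propan-2-yl)phenol)
Product: 2 4-methoxy-5-methyl-2-(propan-2-yl)phenol
Conditions: NaOMe (5 equiv, 25% in MeOH), CuBr (0.2 equiv), DMF, 110 °C, Ar
Reagents that add atoms: sodium methoxide, [Na+].[O-]C
Why: Ullmann-type copper-catalysed methoxylation of the aryl bromide should work on the free bromophenol because the large excess of methoxide outcompetes the hindered phenoxide as the oxygen nucleophile.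

Step 2
Reactants: 2 4-methoxy-5-methyl-2-(propan-2-yl)phenol
Product: 3 2-bromo-4-methoxy-3-methyl-6-(propan-2-yl)phenol
Conditions: NBS (1.0 equiv), CH2Cl2, 0 °C, dark
Reagents that add atoms: N-bromosuccinimide, O=C1CCC(=O)N1Br
Why: Electrophilic aromatic bromination should go ortho to the free hydroxyl (para position blocked), at the only open ortho carbon, which is also less hindered than the carbon between isopropyl and methoxy.

Step 3
Reactants: 3 2-bromo-4-methoxy-3-methyl-6-(propan-2-yl)phenol
Product: 4 1-(benzyloxy)-2-bromo-4-methoxy-3-methyl-6-(propan-2-yl)benzene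
Conditions: BnBr, K2CO3, DMF, 60 °C
Reagents that add atoms: benzyl bromide, BrCc1ccccc1
Why: Williamson ether synthesis masks the phenol so that the bromide cannot couple with itself in step 4.

Step 4
Reactants: 4 1-(benzyloxy)-2-bromo-4-methoxy-3-methyl-6-(propan-2-yl)benzene and 2 4-methoxy-5-methyl-2-(propan-2-yl)phenol (second portion)
Product: 5 1-(benzyloxy)-4-methoxy-2-[4-methoxy-5-methyl-2-(propan-2-yl)phenoxy]-3-methyl-6-(propan-2-yl)benzene
Conditions: CuI (10 mol%), picolinic acid (20 mol%), K3PO4 (2 equiv), DMSO, 100 °C, Ar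
Reagents that add atoms: none
Why: Ullmann diaryl ether synthesis under Cu(I)/picolinic acid catalysis, a system that tolerates ortho substituents on both the aryl halide and the phenol, should join the two thymol-derived rings through oxygen.

Step 5
Reactants: 5 1-(benzyloxy)-4-methoxy-2-[4-methoxy-5-methyl-2-(propan-2-yl)phenoxy]-3-methyl-6-(propan-2-yl)benzene
Product: 6 4-methoxy-2-[4-methoxy-5-methyl-2-(propan-2-yl)phenoxy]-3-methyl-6-(propan-2-yl)phenol
Conditions: H2 (1 atm), 10% Pd/C, EtOAc–EtOH, rt
Reagents that add atoms: none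
Why: Hydrogenolysis of the benzyl ether should free the phenol while the diaryl ether and the methyl ethers stay inert.

Step 6
Reactants: 7 diisopropyl squarate (3,4-di(propan-2-yloxy)cyclobut-3-ene-1,2-dione)
Product: 9 3-methyl-4-(propan-2-yloxy)cyclobut-3-ene-1,2-dione, via adduct 8 (not isolated)
Conditions: MeLi (1.05 equiv), THF, −78 °C; aq. NH4Cl; crude in CH2Cl2, conc. HCl (cat.), rt
Reagents that add atoms: methyllithium, [Li]C
Why: 1,2-Addition of MeLi to one of the two equivalent carbonyls, then acid-induced ionisation of the tertiary allylic alcohol with loss of isopropanol from the resulting oxocarbenium ion, is the established route from squarates to 3-alkoxy-4-alkylcyclobutenediones.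

Step 7
Reactants: 9 3-methyl-4-(propan-2-yloxy)cyclobut-3-ene-1,2-dione
Product: 10 3-hydroxy-4-methylcyclobut-3-ene-1,2-dione
Conditions: 6 M HCl, THF, 50 °C
Reagents that add atoms: water, O
Why: Acid hydrolysis of the vinylogous ester by addition–elimination of water should give the semisquaric acid.

Step 8
Reactants: 10 3-hydroxy-4-methylcyclobut-3-ene-1,2-dione and 6 4-methoxy-2-[4-methoxy-5-methyl-2-(propan-2-yl)phenoxy]-3-methyl-6-(propan-2-yl)phenol
Product: 12 3-{4-methoxy-2-[4-methoxy-5-methyl-2-(propan-2-yl)phenoxy]-3-methyl-6-(propan-2-yl)phenoxy}-4-methylcyclobut-3-ene-1,2-dione, via chloride 11 (not isolated)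
Conditions: (COCl)2 (1.0 equiv), DMF (cat.), CH2Cl2, 0 °C to rt; then 6, Et3N (2.2 equiv), −20 °C to rt
Reagents that add atoms: none
Why: Vilsmeier-type activation turns the vinylogous acid into its very electrophilic vinylogous acid chloride, which the phenol should attack by addition–elimination at the chlorine-bearing carbon (an O-acylation in the vinylogous sense).

Step 9
Reactants: 13 3-methylbutan-2-one and 14 2,4,6-tri(propan-2-yl)benzenesulfonohydrazide
Product: 15 (E)-N'-(3-methylbutan-2-ylidene)-2,4,6-tri(propan-2-yl)benzenesulfonohydrazide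
Conditions: MeOH, HCl (cat.), rt
Reagents that add atoms: none
Why: Condensation of the ketone with the sulfonylhydrazide should give the hydrazone, with the E isomer (sulfonamide nitrogen away from the isopropyl group) favoured.

Step 10
Reactants: 15 (E)-N'-(3-methylbutan-2-ylidene)-2,4,6-tri(propan-2-yl)benzenesulfonohydrazide (1.2 equiv) and 12 3-{4-methoxy-2-[4-methoxy-5-methyl-2-(propan-2-yl)phenoxy]-3-methyl-6-(propan-2-yl)phenoxy}-4-methylcyclobut-3-ene-1,2-dione
Product: 17 rac-3-{4-methoxy-2-[4-methoxy-5-methyl-2-(propan-2-yl)phenoxy]-3-methyl-6-(propan-2-yl)phenoxy}-4-hydroxy-2-methyl-4-(3-methylbut-1-en-2-yl)cyclobut-2-en-1-one, via vinyllithium 16 (not isolated)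
Conditions: 15, n-BuLi (2.4 equiv), THF, −78 to 0 °C (N2 evolution); −78 °C, add 12 in THF; aq. NH4Cl at −78 °C
Reagents that add atoms: none
Why: A Shapiro reaction (dianion at the methyl group, loss of sulfinate and N2) should give vinyllithium 16, which adds 1,2 at −78 °C to the more electrophilic carbonyl of 12, the one next to the aryloxy-bearing carbon (the other is deactivated as a vinylogous ester); the new carbinol stereocentre forms racemic and is removed in step 11.

Step 11
Reactants: 17 rac-3-{4-methoxy-2-[4-methoxy-5-methyl-2-(propan-2-yl)phenoxy]-3-methyl-6-(propan-2-yl)phenoxy}-4-hydroxy-2-methyl-4-(3-methylbut-1-en-2-yl)cyclobut-2-en-1-one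
Product: 21 CNP0335608.0 (2-{4-methoxy-2-[4-methoxy-5-methyl-2-(propan-2-yl)phenoxy]-3-methyl-6-(propan-2-yl)phenoxy}-3-methyl-6-(propan-2-yl)cyclohexa-2,5-diene-1,4-dione), via dienylketene 18 (not isolated), via cyclohexadienone 19 (not isolated), via hydroquinone 20 (not isolated)
Conditions: PhMe (degassed, dilute), 110 °C; cool; then Ag2O (2 equiv), rt
Reagents that add atoms: none
Why: Thermal 4π-electrocyclic opening of the cyclobutenone (bond between ring carbonyl and carbinol carbon), with the hydroxyl turning outward and the 1-isopropylvinyl group inward, should give dienylketene 18, whose 6π-electrocyclisation joins the ketene carbon to the vinyl CH2 to give cyclohexadienone 19; enolisation gives hydroquinone 20, which Ag2O oxidises to the quinone. The closest known reaction is the Liebeskind–Moore ring expansion of 4-alkenyl- and 4-aryl-4-hydroxycyclobutenones to hydroquinones and quinones. The six-membered ring closes by a thermally allowed disrotatory 6π-electrocyclisation that forms the C4–C5 bond of the quinone. No stereocentre is formed and the one in 17 disappears. The step needs the vinyl group, not the hydroxyl, to turn inward on ring opening (otherwise the ketene is trapped as a butenolide), and the strong preference of the donor hydroxyl for outward rotation secures this; the regiochemistry is fixed by the substituent positions on the four-membered ring, the former ring carbonyl ending between C3–Me and C5–H and the former carbinol carbon between C2–OAr and C6–iPr. Ag2O is mild enough to leave the two methoxy-substituted aryl ether rings untouched.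

Compound list
1 | 4-bromothymol (4-bromo-5-methyl-2-(propan-2-yl)phenol) | Cc1cc(O)c(C(C)C)cc1Br | starting material
2 | 4-methoxy-5-methyl-2-(propan-2-yl)phenol | COc1cc(C(C)C)c(O)cc1C | intermediate
3 | 2-bromo-4-methoxy-3-methyl-6-(propan-2-yl)phenol | COc1cc(C(C)C)c(O)c(Br)c1C | intermediate
4 | 1-(benzyloxy)-2-bromo-4-methoxy-3-methyl-6-(propan-2-yl)benzene | COc1cc(C(C)C)c(OCc2ccccc2)c(Br)c1C | intermediate
5 | 1-(benzyloxy)-4-methoxy-2-[4-methoxy-5-methyl-2-(propan-2-yl)phenoxy]-3-methyl-6-(propan-2-yl)benzene | COc1cc(C(C)C)c(OCc2ccccc2)c(Oc2cc(C)c(OC)cc2C(C)C)c1C | intermediate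
6 | 4-methoxy-2-[4-methoxy-5-methyl-2-(propan-2-yl)phenoxy]-3-methyl-6-(propan-2-yl)phenol | COc1cc(C(C)C)c(O)c(Oc2cc(C)c(OC)cc2C(C)C)c1C | intermediate
7 | diisopropyl squarate (3,4-di(propan-2-yloxy)cyclobut-3-ene-1,2-dione) | CC(C)OC1=C(OC(C)C)C(=O)C1=O | starting material
8 | 4-hydroxy-4-methyl-2,3-di(propan-2-yloxy)cyclobut-2-en-1-one (racemic adduct) | CC(C)OC1=C(OC(C)C)C(C)(O)C1=O | intermediate (not isolated)
9 | 3-methyl-4-(propan-2-yloxy)cyclobut-3-ene-1,2-dione | CC(C)OC1=C(C)C(=O)C1=O | intermediate
10 | 3-hydroxy-4-methylcyclobut-3-ene-1,2-dione | CC1=C(O)C(=O)C1=O | intermediate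
11 | 3-chloro-4-methylcyclobut-3-ene-1,2-dione | CC1=C(Cl)C(=O)C1=O | intermediate (not isolated)
12 | 3-{4-methoxy-2-[4-methoxy-5-methyl-2-(propan-2-yl)phenoxy]-3-methyl-6-(propan-2-yl)phenoxy}-4-methylcyclobut-3-ene-1,2-dione | CC1=C(Oc2c(C(C)C)cc(OC)c(C)c2Oc2cc(C)c(OC)cc2C(C)C)C(=O)C1=O | intermediate
13 | 3-methylbutan-2-one | CC(=O)C(C)C | starting material
14 | 2,4,6-tri(propan-2-yl)benzenesulfonohydrazide | CC(C)c1cc(C(C)C)c(S(=O)(=O)NN)c(C(C)C)c1 | starting material
15 | (E)-N'-(3-methylbutan-2-ylidene)-2,4,6-tri(propan-2-yl)benzenesulfonohydrazide | CC(C)/C(C)=N/NS(=O)(=O)c1c(C(C)C)cc(C(C)C)cc1C(C)C | intermediate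
16 | (3-methylbut-1-en-2-yl)lithium | [Li]C(=C)C(C)C | intermediate (not isolated)
17 | rac-3-{4-methoxy-2-[4-methoxy-5-methyl-2-(propan-2-yl)phenoxy]-3-methyl-6-(propan-2-yl)phenoxy}-4-hydroxy-2-methyl-4-(3-methylbut-1-en-2-yl)cyclobut-2-en-1-one | CC1=C(Oc2c(C(C)C)cc(OC)c(C)c2Oc2cc(C)c(OC)cc2C(C)C)C(O)(C(=C)C(C)C)C1=O | intermediate
18 | dienylketene: 3-(aryloxy)-4-hydroxy-2-methyl-5-(propan-2-yl)hexa-1,3,5-trien-1-one, ketenyl and isopropylvinyl groups cis on the central double bond (aryl = the bis(aryl ether) group of 6) | O=C=C(C)/C(Oc2c(C(C)C)cc(OC)c(C)c2Oc2cc(C)c(OC)cc2C(C)C)=C(/O)C(=C)C(C)C | intermediate (not isolated)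
19 | cyclohexadienone: 3-(aryloxy)-4-hydroxy-2-methyl-5-(propan-2-yl)cyclohexa-2,4-dien-1-one | O=C1CC(C(C)C)=C(O)C(Oc2c(C(C)C)cc(OC)c(C)c2Oc2cc(C)c(OC)cc2C(C)C)=C1C | intermediate (not isolated)
20 | hydroquinone: 2-(aryloxy)-3-methyl-6-(propan-2-yl)benzene-1,4-diol | Cc1c(O)cc(C(C)C)c(O)c1Oc1c(C(C)C)cc(OC)c(C)c1Oc1cc(C)c(OC)cc1C(C)C | intermediate (not isolated)
21 | CNP0335608.0, 2-{4-methoxy-2-[4-methoxy-5-methyl-2-(propan-2-yl)phenoxy]-3-methyl-6-(propan-2-yl)phenoxy}-3-methyl-6-(propan-2-yl)cyclohexa-2,5-diene-1,4-dione | COc1cc(C(C)C)c(Oc2c(C)c(OC)cc(C(C)C)c2OC2=C(C)C(=O)C=C(C(C)C)C2=O)cc1C | target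

Total step count: 11.
Longest linear sequence: 8 steps (steps 1, 2, 3, 4, 5, 8, 10, 11); steps 6–7 and step 9 are side branches.

Steps most likely to fail

1. Step 10. The vinyllithium may attack the carbonyl on the methyl side, because the bulky aryloxy group shields the intended carbonyl, or it may expel the aryloxide by conjugate addition–elimination. The fallback keeps the ring expansion but moves the aryl ether formation to the end. It sets out from 9, whose isopropoxy group is known to direct organolithium addition to the neighbouring carbonyl. Vinyllithium 16 (from 15 as in step 10) would be added to 9 at −78 °C to give 4-hydroxy-2-methyl-4-(3-methylbut-1-en-2-yl)-3-(propan-2-yloxy)cyclobut-2-en-1-one F1. Heating in toluene and then Ag2O, as in step 11, should give 3-methyl-6-(propan-2-yl)-2-(propan-2-yloxy)cyclohexa-2,5-diene-1,4-dione F2. Hydrolysis of this vinylogous ester (aq. NaOH, MeOH, then acid) should give 2-hydroxy-3-methyl-6-(propan-2-yl)cyclohexa-2,5-diene-1,4-dione F3. Thionyl chloride with catalytic DMF should convert it into 2-chloro-3-methyl-6-(propan-2-yl)cyclohexa-2,5-diene-1,4-dione F4. Addition–elimination of phenol 6 on F4 (Cs2CO3, MeCN, rt) comes back to the route at 21.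

2. Step 4. Copper insertion into the C–Br bond flanked by benzyloxy and methyl may be so slow that protodebromination and oxidation of the electron-rich phenol take over. The fallback forms the same C–O bond by addition–elimination on a quinone and sets out from 3. Oxidation of 3 with ceric ammonium nitrate (MeCN–H2O, 0 °C) should give 2-bromo-3-methyl-6-(propan-2-yl)cyclohexa-2,5-diene-1,4-dione F5. Phenol 2 with Cs2CO3 in MeCN should displace the bromide to give 2-[4-methoxy-5-methyl-2-(propan-2-yl)phenoxy]-3-methyl-6-(propan-2-yl)cyclohexa-2,5-diene-1,4-dione F6. Reduction with Na2S2O4 (EtOAc–H2O) should give 2-[4-methoxy-5-methyl-2-(propan-2-yl)phenoxy]-3-methyl-6-(propan-2-yl)benzene-1,4-diol F7. Methylation with one equivalent of Me2SO4 and K2CO3 in acetone should take place at the less hindered hydroxyl (between methyl and hydrogen) and not at the one between aryloxy and isopropyl. This comes back to the route at 6.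

3. Step 8. Chloride 11 may be consumed by base-induced self-condensation through its acidic methyl group, or by traces of water, faster than the doubly ortho-substituted phenol attacks. The fallback introduces the methyl group after the ether bond and sets out from 6. Phenol 6 with one equivalent of commercial squaric acid dichloride (3,4-dichlorocyclobut-3-ene-1,2-dione) and Et3N in CH2Cl2 at −40 °C should give 3-chloro-4-{4-methoxy-2-[4-methoxy-5-methyl-2-(propan-2-yl)phenoxy]-3-methyl-6-(propan-2-yl)phenoxy}cyclobut-3-ene-1,2-dione F8. Stille coupling with tetramethylstannane (Pd catalyst, tri(2-furyl)phosphine, CuI, MeCN, 50 °C) should then replace the chloride by methyl and comes back to the route at 12.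

Further compounds
F1 | step 10 | 4-hydroxy-2-methyl-4-(3-methylbut-1-en-2-yl)-3-(propan-2-yloxy)cyclobut-2-en-1-one (racemic) | CC(C)OC1=C(C)C(=O)C1(O)C(=C)C(C)C
F2 | step 10 | 3-methyl-6-(propan-2-yl)-2-(propan-2-yloxy)cyclohexa-2,5-diene-1,4-dione | CC(C)OC1=C(C)C(=O)C=C(C(C)C)C1=O
F3 | step 10 | 2-hydroxy-3-methyl-6-(propan-2-yl)cyclohexa-2,5-diene-1,4-dione | OC1=C(C)C(=O)C=C(C(C)C)C1=O
F4 | step 10 | 2-chloro-3-methyl-6-(propan-2-yl)cyclohexa-2,5-diene-1,4-dione | ClC1=C(C)C(=O)C=C(C(C)C)C1=O
F5 | step 4 | 2-bromo-3-methyl-6-(propan-2-yl)cyclohexa-2,5-diene-1,4-dione | BrC1=C(C)C(=O)C=C(C(C)C)C1=O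
F6 | step 4 | 2-[4-methoxy-5-methyl-2-(propan-2-yl)phenoxy]-3-methyl-6-(propan-2-yl)cyclohexa-2,5-diene-1,4-dione | COc1cc(C(C)C)c(OC2=C(C)C(=O)C=C(C(C)C)C2=O)cc1C
F7 | step 4 | 2-[4-methoxy-5-methyl-2-(propan-2-yl)phenoxy]-3-methyl-6-(propan-2-yl)benzene-1,4-diol | COc1cc(C(C)C)c(Oc2c(C)c(O)cc(C(C)C)c2O)cc1C
F8 | step 8 | 3-chloro-4-{4-methoxy-2-[4-methoxy-5-methyl-2-(propan-2-yl)phenoxy]-3-methyl-6-(propan-2-yl)phenoxy}cyclobut-3-ene-1,2-dione | ClC1=C(Oc2c(C(C)C)cc(OC)c(C)c2Oc2cc(C)c(OC)cc2C(C)C)C(=O)C1=O
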